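## Structural features

The target is a dearomatised acylphloroglucinol. Ring A is an enolised cyclohexane-1,3,5-trione, numbered C1 (gem-diprenyl carbon), C2 (ketone), C3, C4 (ketone), C5 (bearing the 3-methylbutanoyl group) and C6 (enol carbon). C3 is the spiro atom shared with ring B (C3, C7, C8, C9, C10, C11), and ring B is trans-fused along C8–C9 to cyclopentane ring C (C8, C14, C13, C12, C9). There are five stereocentres: four are contiguous (C14 tertiary methyl carbinol, C8 and C9 ring-fusion methines, C10 tertiary methyl carbinol) and the fifth, the quaternary spiro carbon C3, is 1,3 to C10 across C11. For the tautomer drawn the configuration is (3S,8S,9R,10S,14R). In the chair of ring B the C10 hydroxyl is axial and syn to the C4 carbonyl arm on C3, while the C10 methyl, C12 and C14 are equatorial. The fragile elements are the acidic enolised β-triketone (O- versus C-alkylation, retro-Claisen cleavage), two tertiary alcohols that eliminate under acid, and two prenyl alkenes that exclude strong acid, oxidants and hydrogenation late in the route. The real difficulty is C3: it is stereogenic only because its two carbonyl arms differ (C2 leads to the diprenyl carbon, C4 to the acyl-bearing carbon), so two geminal carboxyl groups must be told apart relative to remote centres; the second problem is a trans-hydrindane with a tertiary carbinol next to the ring fusion. The key step exploits the fact that, with C10 as a ketone and C3 as a malonate carbon, the atoms C10, C11, C3 and C7 of ring B form a symmetric cyclobutanone, while C8 and C9 are the alkene carbons of a ring C cyclopentene that already carries C14. The later differentiation of the C3 arms exploits the syn-axial relation of C10–O and C4.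

## Logic of the disconnections

17 to 15: the two C1–CH2 bonds of the prenyl groups are cut. C1 is the only ring A carbon that still carries hydrogen between two carbonyls and does not bear the acyl group, so both prenyl groups can enter last and the acid- and oxidant-sensitive alkenes stay out of every earlier step. Ten carbons are removed. The forward step must alkylate on carbon, not oxygen, twice at the same atom, with two free tertiary alcohols present.

15 to 11 and 12: ring A is opened at C1–C2 and C4–C5, the C10 oxygen is re-attached to C4 as a lactone and the C14 hydroxyl is masked as a silyl ether. The three-carbon unit C1–C6–C5 with its acyl group is the diketone 12. Its terminal carbon must find C2 and its central carbon must find C4, so the two carboxyl arms on C3 have to differ in reactivity: an acid chloride in 11 for the first bond, a lactone for the second. The forward step needs chemoselective acylation at the acid chloride, then a Claisen closure onto the lactone that releases the C10 carbinol.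

11 to 9 to 7: functional-group changes only (acid chloride from acid, acid from isopropyl ester, temporary silylation of C14–OH). The demand is hydrolysis of a hindered ester without loss of the arm differentiation; this is met because the lactone can only re-form from the arm syn to C10–O.

7 to 5: the C10–CH3 bond and the lactone O–C4 bond are cut. Methyl addition to the C10 ketone from the equatorial side gives an axial alkoxide that is syn-axial to one ester only. Lactonisation therefore desymmetrises the geminal diester and fixes C10 and C3 in one operation. The forward step needs equatorial attack on an enolisable ketone without attack on the esters.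

5 to 2 and 3: the C9–C10 and C7–C8 bonds are cut. This removes ring B and two stereocentres and leaves two small partners, one symmetric and achiral, the other carrying C14 from the chiral pool. The forward step must insert an unactivated cyclic alkene into a cyclobutanone C–C bond with control of regiochemistry (C10 to C9), of face (C7 syn to the C14 hydroxyl) and of the ring fusion (trans, by equilibration at C9).

2 to 1: the C8=C9 bond is cut by ring-closing metathesis. C14 is bought with its configuration and is not touched. 3 and 12 are purchased.

## Other disconnections considered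

Alternative 1: The cut is C3–C11 together with the lactone O–C10 bond. It leads back to the monocyclic malonate A1, in which ring C already carries the C14 carbinol, a CH2–CH(CO2Me)2 arm on C8 and an isopropenyl group on C9.
- Forward step: Mn(OAc)3 (trivalent manganese) would oxidise the malonate C–H to the malonyl radical, which should add 6-endo to the terminal carbon of the 1,1-disubstituted alkene. Oxidation of the tertiary C10 radical and capture of the cation by the syn ester carbonyl would give the bridged lactone ester A2.
- In its favour: oxidative radical cyclisation of malonates with lactone termination is an established reaction type. Ring B, the C10–O bond and the differentiation of the two esters arise in one operation, and A2 is the methyl-ester analogue of 7, reached without an organometallic addition.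
- Against it here: the 6-endo/5-exo partition, loss of a proton from the C10 cation in competition with lactonisation, a free tertiary C14 alcohol in hot acetic acid and a stoichiometric oxidant. Above all, A1 contains three contiguous stereocentres that must be assembled first (conjugate addition and enolate trapping on a cyclopentenone, methyl addition, absolute control from an external catalyst), estimated at four to five steps.
- Comparison: on mechanistic security of the key step the alternative is the better plan. On the stereochemical logic at C3 and C10 it is the equal of the chosen plan (same syn-axial lactone argument). On step economy the chosen plan is shorter by about two to three steps, because 7 is reached in three steps from purchased materials.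

Alternative 2: The cuts are C8–C14 and C9–C12, so ring C is annulated onto a ring B enone. The product drawn for this step is a gem-diester, so the substrate is read as the achiral enone gem-diester A3 and not as a spiro compound.
- Forward step: Rh(acac)(C2H4)2 with BINAP (monovalent rhodium) would transfer the 4-chlorobut-1-en-2-yl group of boron reagent A4 to C8 (Hayashi–Miyaura conjugate addition). KOtBu would then alkylate the C9 enolate with the pendant chloride (5-exo-tet) and equilibrate C9, giving the trans-fused methylene hydrindanone A5.
- In its favour: a catalytic asymmetric step of a well-precedented type on cyclohexenones. The absolute configuration comes from the ligand and does not depend on the optical purity of a terpene; on this point it is the better plan. The trans fusion rests on the same thermodynamic argument as in the chosen plan (equal).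
- Against it here: C14 arrives as an exocyclic methylene. Its conversion into the tertiary carbinol of the right configuration needs a Markovnikov hydration with facial control at a centre flanked only by the ring fusion, with the C10 ketone spared. That is an open stereochemical problem and one or two further steps, whereas the chosen plan buys C14. α-Substituted alkenyl boron reagents are slow partners, and A3 is not a catalogue compound (about three steps).
- Comparison: the stage equivalent to 5 would be reached in about five to six steps against two. Mechanistic security is better; stereochemical completeness is worse.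

Alternative 3: The cut is C10–C11 with C3 taken as a ketone. It leads back to the bromomethyl ketone A6 (methyl ketone on C9, CH2–CO–CH2Br arm on C8, silyl ether on C14).
- Forward step: SmI2 (divalent samarium) would reduce the C–Br bond to the samarium enolate of the C3 ketone, which would add to the C10 methyl ketone and give the ketol A7.
- In its favour: a mild, neutral ring closure of a known type that creates ring B and the C10 carbinol together through a samarium-bridged transition state. The bromide fixes which ketone becomes the enolate. For C10 it avoids an organometallic addition to a hindered ketone, and on that point it is the equal of the chosen plan.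
- Against it here: C3 is left as a ketone. The quaternary spiro centre and both carbonyl arms still have to be installed, and no lactone is available to tell the arms apart, so C3 would be set by a late intermolecular event. The β-hydroxy ketone A7 is also open to retro-aldol cleavage and dehydration.
- Comparison: this is the longest plan, about five steps to A6 and at least five more for ring A from a ketone. The chosen plan carries C3 at the malonate oxidation level from its first C–C bond formation.

Key step: step 2

Assumptions:
- Stereodescriptors refer to the tautomers drawn.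
- The optical purity of the product cannot exceed that of the commercial (R)-(−)-linalool lot; enrichment by crystallisation of 5 or 9 is assumed if needed.
- The "alkoxide" control at C14 is replaced by a neutral hydroxyl acting as hydrogen-bond donor, because a base strong enough to form the alkoxide would enolise 3.

## Route

Step 1
Reactants: 1 (R)-(−)-linalool, (3R)-3,7-dimethylocta-1,6-dien-3-ol
Product: 2 (1R)-1-methylcyclopent-2-en-1-ol
Conditions: (H2IMes)(PCy3)Cl2Ru=CHPh (second-generation Grubbs catalyst, 0.5 mol%), CH2Cl2, 40 °C; ethyl vinyl ether quench; distillation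
Reagents that add atoms: none
Why: Ring-closing metathesis between the vinyl group and the trisubstituted alkene, driven by loss of volatile isobutene and helped by the allylic hydroxyl; C14 is not involved, so the R configuration of the terpene is carried over unchanged.

Step 2
Reactants: 2 (1R)-1-methylcyclopent-2-en-1-ol; 3 diisopropyl 3-oxocyclobutane-1,1-dicarboxylate
Product: 5 diisopropyl (3R,3aS,7aR)-3-hydroxy-3-methyl-7-oxooctahydro-5H-indene-5,5-dicarboxylate, via cis-fused ketone 4 (not isolated)
Conditions: Ni(cod)2 (10 mol%), PCy3 (20 mol%), 2 (3 equiv), slow addition of 3, PhMe, 100 °C; then DBU (0.5 equiv), 60 °C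
Reagents that add atoms: none
Why: Proposed new method: zerovalent nickel carrying PCy3 should bind the strained ketone of 3 and the alkene of 2 and couple them oxidatively to an oxanickelacyclopentane (C10–C9 bond, nickel on C8 and on the carbonyl oxygen); β-carbon elimination then opens the four-membered ring at C10–C7 (either α-bond, as 3 is symmetric) to a seven-membered nickelacycle (Ni–C7, Ni–C8), and C(sp3)–C(sp3) reductive elimination forms C7–C8. The closest known reaction types are the nickel-catalysed intermolecular insertion of alkynes into cyclobutanones and the rhodium-catalysed insertion of tethered alkenes into cyclobutanones; the intermolecular union with an unactivated cyclic alkene is the unproven part. Ring B closes as a formal intermolecular [4+2] (two-carbon ring expansion), the ring-closing event being reductive elimination from the seven-membered metallacycle and not a cyclisation onto a π-bond. Regiochemistry (C10 to C9) should follow from sterics, since C–C bond formation occurs at the alkene carbon remote from quaternary C14, and this orientation also places the nickel-bound carbonyl oxygen next to the free C14 hydroxyl, which can hydrogen-bond to it. C8 is controlled by the face: the metal should add on the face carrying OH (smaller than CH3 and the only face offering the hydrogen bond), and C7 is delivered with retention, so C7 ends cis to the C14 hydroxyl. C9 is first set by syn addition (cis-fused 4) and then corrected thermodynamically: DBU equilibrates the centre α to the ketone to trans-fused 5, expected to be the more stable epimer because both ring C bonds are then equatorial on ring B and C14 avoids the axial ester. β-Hydride loss is blocked by the substrates themselves (C3 and C14 are quaternary, the C9–H is anti to nickel), and the tertiary carbinol cannot isomerise to a ketone. Toluene keeps the hydroxyl free for the directing hydrogen bond, and slow addition of 3 to an excess of volatile, recoverable 2 limits self-reaction of the cyclobutanone.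

Step 3
Reactants: 5 diisopropyl (3R,3aS,7aR)-3-hydroxy-3-methyl-7-oxooctahydro-5H-indene-5,5-dicarboxylate
Product: 7 isopropyl (1S,2R,5R,6S,8S)-5-hydroxy-1,5-dimethyl-9-oxo-10-oxatricyclo[6.2.1.0^2,6]undecane-8-carboxylate, via hydroxy diester 6 (not isolated)
Conditions: MeLi, CeCl3 (3.3 equiv each), THF, −78 → 23 °C; aq. NH4Cl
Reagents that add atoms: methylcerium dichloride (from MeLi and CeCl3), C[Ce](Cl)Cl
Why: Organocerium 1,2-addition to an enolisable ketone (one equivalent is consumed by the C14 hydroxyl); axial approach to C10 is blocked by the syn-axial ester on C3, so methyl should enter equatorially and the C10 oxygen ends axial (10S). This alkoxide is 1,3-diaxial to one ester only and closes the γ-lactone by transesterification on warming, which fixes C3 (the lactone carbonyl becomes C4); any 6 that survives converges with 7 in step 4.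

Step 4
Reactants: 7 isopropyl (1S,2R,5R,6S,8S)-5-hydroxy-1,5-dimethyl-9-oxo-10-oxatricyclo[6.2.1.0^2,6]undecane-8-carboxylate
Product: 9 (1S,2R,5R,6S,8S)-5-hydroxy-1,5-dimethyl-9-oxo-10-oxatricyclo[6.2.1.0^2,6]undecane-8-carboxylic acid, via dihydroxy diacid 8 (not isolated)
Conditions: KOH, EtOH–H2O, 80 °C; then 2 M HCl to pH 2, 0 → 23 °C
Reagents that add atoms: potassium hydroxide, [K+].[OH-]
Why: Saponification opens the lactone and hydrolyses the hindered isopropyl ester; on acidification only the axial carboxyl is syn to the axial C10 hydroxyl, so the γ-lactone should re-form at C4 alone and C2 stays as the free acid. The C3 configuration is thus regenerated from C10, and cold acidification avoids decarboxylation of the malonic acid.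

Step 5
Reactants: 9 (1S,2R,5R,6S,8S)-5-hydroxy-1,5-dimethyl-9-oxo-10-oxatricyclo[6.2.1.0^2,6]undecane-8-carboxylic acid
Product: 11 (1S,2R,5R,6S,8R)-1,5-dimethyl-9-oxo-5-[(trimethylsilyl)oxy]-10-oxatricyclo[6.2.1.0^2,6]undecane-8-carbonyl chloride, via bis-silyl derivative 10 (not isolated)
Conditions: (Me3Si)2NH, cat. Me3SiOTf, CH2Cl2, 23 °C; evaporate; (COCl)2, cat. DMF, CH2Cl2, 0 → 23 °C; evaporate, use crude
Reagents that add atoms: hexamethyldisilazane, C[Si](C)(C)N[Si](C)(C)C; oxalyl chloride, ClC(=O)C(Cl)=O
Why: Silylation of the acid and the tertiary alcohol, then conversion of the silyl ester into the acid chloride by the Vilsmeier-type chloride donor under neutral conditions (loss of Me3SiCl, CO and CO2), which the tertiary silyl ether and the lactone should survive. The acyl chloride carbon has no α-hydrogen, so no ketene can form; the descriptor at C3 changes by priority only.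

Step 6
Reactants: 11 (1S,2R,5R,6S,8R)-1,5-dimethyl-9-oxo-5-[(trimethylsilyl)oxy]-10-oxatricyclo[6.2.1.0^2,6]undecane-8-carbonyl chloride; 12 6-methylheptane-2,4-dione
Product: 15 (1S,3'R,3a'S,7'S,7a'R)-3',4,7'-trihydroxy-3',7'-dimethyl-3-(3-methylbutanoyl)octahydrospiro[cyclohex-3-ene-1,5'-indene]-2,6-dione, via triketone lactone 13 (not isolated), via silyl-protected spiro trione 14 (not isolated)
Conditions: 12 (3 equiv), LiN(iPr)2 (6 equiv), THF, −78 → 0 °C; add 11 at −78 °C; warm to 40 °C; then 1 M HCl, THF, 23 °C
Reagents that add atoms: none
Why: The 1,3-diketone dianion is acylated at its terminal carbon (C1) by the acid chloride, which is far more electrophilic than the lactone, to give the 1,3,5-triketone. Its dianion then closes ring A by an intramolecular Claisen (Dieckmann-type, 6-exo-trig) attack of C5 on the strained lactone carbonyl C4, expelling the C10 alkoxide, and is driven by deprotonation of the tricarbonyl methine. Because the lactone arm is the one syn to C10–O, C3 is carried through as 3S; the acidic work-up cleaves the tertiary silyl ether.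

Step 7
Reactants: 15 (1S,3'R,3a'S,7'S,7a'R)-3',4,7'-trihydroxy-3',7'-dimethyl-3-(3-methylbutanoyl)octahydrospiro[cyclohex-3-ene-1,5'-indene]-2,6-dione
Product: 17 (1S,3'R,3a'S,7'S,7a'R)-3',4,7'-trihydroxy-3',7'-dimethyl-3-(3-methylbutanoyl)-5,5-bis(3-methylbut-2-en-1-yl)octahydrospiro[cyclohex-3-ene-1,5'-indene]-2,6-dione (CNP0198642.2), via monoprenyl trione 16 (not isolated)
Conditions: prenyl bromide (2.5 equiv), NaOMe (4 equiv), MeOH, 0 → 23 °C; aq. NH4Cl
Reagents that add atoms: 1-bromo-3-methylbut-2-ene (prenyl bromide), CC(C)=CCBr
Why: Double C-alkylation of the polyanion of an enolised acylphloroglucinol-type β-triketone, as in the exhaustive C-alkylation of acylphloroglucinols; C1 is the only ring carbon with hydrogens between two carbonyls and is more nucleophilic than the acyl-bearing C5, and the soft allylic bromide favours carbon over oxygen. C1 is not stereogenic and the tertiary alcohols should not be alkylated under methoxide.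

## Compound list

1 | (R)-(−)-linalool, (3R)-3,7-dimethylocta-1,6-dien-3-ol | C=C[C@](C)(O)CCC=C(C)C | starting material
2 | (1R)-1-methylcyclopent-2-en-1-ol | C[C@@]1(O)CCC=C1 | intermediate
3 | diisopropyl 3-oxocyclobutane-1,1-dicarboxylate | CC(C)OC(=O)C1(C(=O)OC(C)C)CC(=O)C1 | starting material
4 | diisopropyl (3R,3aS,7aS)-3-hydroxy-3-methyl-7-oxooctahydro-5H-indene-5,5-dicarboxylate (cis-fused; C7 and C10 both on the hydroxyl face) | CC(C)OC(=O)C1(C(=O)OC(C)C)C[C@H]2[C@H](CC[C@@]2(C)O)C(=O)C1 | intermediate (not isolated)
5 | diisopropyl (3R,3aS,7aR)-3-hydroxy-3-methyl-7-oxooctahydro-5H-indene-5,5-dicarboxylate (trans-fused) | CC(C)OC(=O)C1(C(=O)OC(C)C)C[C@H]2[C@@H](CC[C@@]2(C)O)C(=O)C1 | intermediate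
6 | diisopropyl (3R,3aS,7S,7aR)-3,7-dihydroxy-3,7-dimethyloctahydro-5H-indene-5,5-dicarboxylate | CC(C)OC(=O)C1(C(=O)OC(C)C)C[C@H]2[C@@H](CC[C@@]2(C)O)[C@@](C)(O)C1 | intermediate (not isolated)
7 | isopropyl (1S,2R,5R,6S,8S)-5-hydroxy-1,5-dimethyl-9-oxo-10-oxatricyclo[6.2.1.0^2,6]undecane-8-carboxylate (γ-lactone from C10–O to C4; ester arm is C2) | CC(C)OC(=O)[C@@]12C[C@H]3[C@@H](CC[C@@]3(C)O)[C@@](C)(OC1=O)C2 | intermediate
8 | (3R,3aS,7S,7aR)-3,7-dihydroxy-3,7-dimethyloctahydro-5H-indene-5,5-dicarboxylic acid | OC(=O)C1(C(O)=O)C[C@H]2[C@@H](CC[C@@]2(C)O)[C@@](C)(O)C1 | intermediate (not isolated)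
9 | (1S,2R,5R,6S,8S)-5-hydroxy-1,5-dimethyl-9-oxo-10-oxatricyclo[6.2.1.0^2,6]undecane-8-carboxylic acid | OC(=O)[C@@]12C[C@H]3[C@@H](CC[C@@]3(C)O)[C@@](C)(OC1=O)C2 | intermediate
10 | trimethylsilyl (1S,2R,5R,6S,8R)-1,5-dimethyl-9-oxo-5-[(trimethylsilyl)oxy]-10-oxatricyclo[6.2.1.0^2,6]undecane-8-carboxylate | C[Si](C)(C)OC(=O)[C@@]12C[C@H]3[C@@H](CC[C@@]3(C)O[Si](C)(C)C)[C@@](C)(OC1=O)C2 | intermediate (not isolated)
11 | (1S,2R,5R,6S,8R)-1,5-dimethyl-9-oxo-5-[(trimethylsilyl)oxy]-10-oxatricyclo[6.2.1.0^2,6]undecane-8-carbonyl chloride | ClC(=O)[C@@]12C[C@H]3[C@@H](CC[C@@]3(C)O[Si](C)(C)C)[C@@](C)(OC1=O)C2 | intermediate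
12 | 6-methylheptane-2,4-dione | CC(=O)CC(=O)CC(C)C | starting material
13 | 1-[(1S,2R,5R,6S,8S)-1,5-dimethyl-9-oxo-5-[(trimethylsilyl)oxy]-10-oxatricyclo[6.2.1.0^2,6]undecan-8-yl]-7-methyloctane-1,3,5-trione | CC(C)CC(=O)CC(=O)CC(=O)[C@@]12C[C@H]3[C@@H](CC[C@@]3(C)O[Si](C)(C)C)[C@@](C)(OC1=O)C2 | intermediate (not isolated)
14 | (1S,3'R,3a'S,7'S,7a'R)-4,7'-dihydroxy-3',7'-dimethyl-3-(3-methylbutanoyl)-3'-[(trimethylsilyl)oxy]octahydrospiro[cyclohex-3-ene-1,5'-indene]-2,6-dione | C1C(=O)[C@@]2(C[C@H]3[C@@H](CC[C@@]3(C)O[Si](C)(C)C)[C@@](C)(O)C2)C(=O)C(C(=O)CC(C)C)=C1O | intermediate (not isolated)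
15 | (1S,3'R,3a'S,7'S,7a'R)-3',4,7'-trihydroxy-3',7'-dimethyl-3-(3-methylbutanoyl)octahydrospiro[cyclohex-3-ene-1,5'-indene]-2,6-dione (ring A with C1 as CH2) | C1C(=O)[C@@]2(C[C@H]3[C@@H](CC[C@@]3(C)O)[C@@](C)(O)C2)C(=O)C(C(=O)CC(C)C)=C1O | intermediate
16 | (1S,3'R,3a'S,7'S,7a'R)-3',4,7'-trihydroxy-3',7'-dimethyl-3-(3-methylbutanoyl)-5-(3-methylbut-2-en-1-yl)octahydrospiro[cyclohex-3-ene-1,5'-indene]-2,6-dione (C1 monoprenylated, enolisable, configuration at C1 undefined) | CC(C)=CCC1C(=O)[C@@]2(C[C@H]3[C@@H](CC[C@@]3(C)O)[C@@](C)(O)C2)C(=O)C(C(=O)CC(C)C)=C1O | intermediate (not isolated)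
17 | (1S,3'R,3a'S,7'S,7a'R)-3',4,7'-trihydroxy-3',7'-dimethyl-3-(3-methylbutanoyl)-5,5-bis(3-methylbut-2-en-1-yl)octahydrospiro[cyclohex-3-ene-1,5'-indene]-2,6-dione, CNP0198642.2, (3S,8S,9R,10S,14R) in the ring numbering used above | CC(C)=CCC1(CC=C(C)C)C(=O)[C@@]2(C[C@H]3[C@@H](CC[C@@]3(C)O)[C@@](C)(O)C2)C(=O)C(C(=O)CC(C)C)=C1O | target

## Step count and least certain steps

Total step count: 7. Longest linear sequence: 7 steps (1 to 17); 3 and 12 are purchased and enter at steps 2 and 6.

Step 2 (key step, proposed new method). The most likely failure is that oxidative cyclisation between the nickel-bound ketone and an unactivated 1,2-disubstituted alkene next to a quaternary carbon does not compete. The catalyst would then be consumed by self-coupling of the cyclobutanone, by decarbonylation, or by β-oxygen elimination of the C14 hydroxyl from the C8–nickel intermediate. Secondary risks are reversed regiochemistry and a C9 equilibrium that does not lie far enough on the trans side.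

Fallback (known chemistry only; sets out from 2 and comes back at 5):
- 2 is silylated with (bromomethyl)chlorodimethylsilane (Et3N, DMAP, CH2Cl2) to (R)-(bromomethyl)dimethyl[(1-methylcyclopent-2-en-1-yl)oxy]silane F1.
- Slow addition of Bu3SnH with AIBN and excess tert-butyl isocyanide in benzene at 80 °C (silicon-tethered radical cyclisation of the Ueno–Stork type) closes the five-membered ring 5-exo. This places C7 on C8 from the oxygen face, and the C9 radical is trapped on the opposite, convex face to give the bicyclic siloxane nitrile F2.
- Tamao oxidation (KF, KHCO3, H2O2, THF–MeOH) gives the nitrile diol F3.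
- Excess MeLi followed by aqueous acid gives the methyl ketone diol F4.
- I2, PPh3 and imidazole convert the primary alcohol into the iodide F5.
- Br2 in MeOH at 0 °C brominates the methyl group to give the bromomethyl ketone F6.
- Diisopropyl malonate with Cs2CO3 in DMF is alkylated first by the α-bromoketone (C3–C11) and then intramolecularly by the iodide (C3–C7), closing ring B to 5.

Step 3. The risk is poor facial selectivity in the methyl addition, for example axial delivery through cerium bridging the ketone and the axial ester, or competing attack on an ester.

Fallback (sets out from 5 and comes back at 9):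
- Wittig methylenation (Ph3P=CH2, THF) gives the methylidene diester F7.
- Saponification (KOH, EtOH–H2O) gives the methylidene diacid F8.
- Iodolactonisation (I2, NaHCO3) gives the iodolactone acid F9; only the axial carboxyl can reach C10, so the oxygen is delivered intramolecularly to the axial position.
- Radical deiodination (Bu3SnH, AIBN, PhMe, 80 °C) gives 9.

Step 6. The risks are proton transfer or double acylation in place of clean C-acylation, attack of the dianion on the lactone carbonyl (which would join C1 to the wrong arm), and a slow Claisen closure because the nucleophile is a stabilised diketonate.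

Fallback (sets out from 11 and 12 and comes back at 13):
- 12 is converted (Me3SiCl, Et3N; then LiN(iPr)2, Me3SiCl) into 6-methyl-2,4-bis(trimethylsilyloxy)hepta-1,3-diene F10.
- F10 is acylated at its terminal carbon by 11 under neutral Mukaiyama-type conditions (cat. Me3SiOTf, CH2Cl2, −78 → 20 °C), giving 13 as an isolated compound after aqueous work-up.
- Ring closure is then run as a separate operation (KOtBu, THF, 0 → 23 °C) and followed by the same acidic work-up.

Step 7. The risks are alkylation on oxygen, a stop after the first alkylation, alkylation at C5, and retro-Claisen opening of ring A by methoxide once C1 is quaternary.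

Fallback (sets out from 15 and comes back at 17):
- Tsuji–Trost bis-allylation with allyl methyl carbonate and Pd(PPh3)4 (zerovalent palladium) in THF gives the 5,5-diallyl spiro trione F11; O-allyl products re-ionise and are funnelled to carbon.
- Double cross-metathesis with 2-methylbut-2-ene using (H2IMes)Cl2Ru=CH(C6H4-2-OiPr) (second-generation Hoveyda–Grubbs catalyst) converts both allyl groups into prenyl groups.

## Further compounds

F1 | step 2 | (R)-(bromomethyl)dimethyl[(1-methylcyclopent-2-en-1-yl)oxy]silane | C[C@@]1(O[Si](C)(C)CBr)CCC=C1
F2 | step 2 | (3aS,4R,6aR)-2,2,6a-trimethylhexahydro-2H-cyclopenta[d][1,2]oxasilole-4-carbonitrile | C[Si]1(C)C[C@H]2[C@@H](CC[C@@]2(C)O1)C#N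
F3 | step 2 | (1R,2R,3R)-3-hydroxy-2-(hydroxymethyl)-3-methylcyclopentane-1-carbonitrile | OC[C@H]1[C@@H](CC[C@@]1(C)O)C#N
F4 | step 2 | 1-[(1R,2R,3R)-3-hydroxy-2-(hydroxymethyl)-3-methylcyclopentyl]ethan-1-one | OC[C@H]1[C@@H](CC[C@@]1(C)O)C(C)=O
F5 | step 2 | 1-[(1R,2S,3R)-3-hydroxy-2-(iodomethyl)-3-methylcyclopentyl]ethan-1-one | IC[C@H]1[C@@H](CC[C@@]1(C)O)C(C)=O
F6 | step 2 | 2-bromo-1-[(1R,2S,3R)-3-hydroxy-2-(iodomethyl)-3-methylcyclopentyl]ethan-1-one | IC[C@H]1[C@@H](CC[C@@]1(C)O)C(=O)CBr
F7 | step 3 | diisopropyl (3R,3aS,7aR)-3-hydroxy-3-methyl-7-methylideneoctahydro-5H-indene-5,5-dicarboxylate | CC(C)OC(=O)C1(C(=O)OC(C)C)C[C@H]2[C@@H](CC[C@@]2(C)O)C(=C)C1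
F8 | step 3 | (3R,3aS,7aR)-3-hydroxy-3-methyl-7-methylideneoctahydro-5H-indene-5,5-dicarboxylic acid | OC(=O)C1(C(O)=O)C[C@H]2[C@@H](CC[C@@]2(C)O)C(=C)C1
F9 | step 3 | (1S,2R,5R,6S,8S)-5-hydroxy-1-(iodomethyl)-5-methyl-9-oxo-10-oxatricyclo[6.2.1.0^2,6]undecane-8-carboxylic acid | OC(=O)[C@@]12C[C@H]3[C@@H](CC[C@@]3(C)O)[C@@](CI)(OC1=O)C2
F10 | step 6 | 6-methyl-2,4-bis(trimethylsilyloxy)hepta-1,3-diene (double-bond geometry immaterial) | C=C(O[Si](C)(C)C)C=C(O[Si](C)(C)C)CC(C)C
F11 | step 7 | (1S,3'R,3a'S,7'S,7a'R)-3',4,7'-trihydroxy-3',7'-dimethyl-3-(3-methylbutanoyl)-5,5-di(prop-2-en-1-yl)octahydrospiro[cyclohex-3-ene-1,5'-indene]-2,6-dione | C=CCC1(CC=C)C(=O)[C@@]2(C[C@H]3[C@@H](CC[C@@]3(C)O)[C@@](C)(O)C2)C(=O)C(C(=O)CC(C)C)=C1O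
A1 | alternative 1 | dimethyl 2-{[(1S,2R,5R)-2-hydroxy-2-methyl-5-(prop-1-en-2-yl)cyclopentyl]methyl}malonate | COC(=O)C(C[C@H]1[C@@H](CC[C@@]1(C)O)C(C)=C)C(=O)OC
A2 | alternative 1 | methyl (1S,2R,5R,6S,8S)-5-hydroxy-1,5-dimethyl-9-oxo-10-oxatricyclo[6.2.1.0^2,6]undecane-8-carboxylate | COC(=O)[C@@]12C[C@H]3[C@@H](CC[C@@]3(C)O)[C@@](C)(OC1=O)C2
A3 | alternative 2 | dimethyl 5-oxocyclohex-3-ene-1,1-dicarboxylate | COC(=O)C1(C(=O)OC)CC=CC(=O)C1
A4 | alternative 2 | 2-(4-chlorobut-1-en-2-yl)-4,4,5,5-tetramethyl-1,3,2-dioxaborolane | ClCCC(=C)B1OC(C)(C)C(C)(C)O1
A5 | alternative 2 | dimethyl (3aS,7aR)-3-methylidene-7-oxooctahydro-5H-indene-5,5-dicarboxylate | COC(=O)C1(C(=O)OC)C[C@H]2[C@@H](CCC2=C)C(=O)C1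
A6 | alternative 3 | 1-bromo-3-{(1S,2R,5R)-5-acetyl-2-methyl-2-[(trimethylsilyl)oxy]cyclopentyl}propan-2-one | BrCC(=O)C[C@H]1[C@@H](CC[C@@]1(C)O[Si](C)(C)C)C(C)=O
A7 | alternative 3 | (3R,3aS,7S,7aR)-7-hydroxy-3,7-dimethyl-3-[(trimethylsilyl)oxy]octahydro-5H-inden-5-one | O=C1C[C@H]2[C@@H](CC[C@@]2(C)O[Si](C)(C)C)[C@@](C)(O)C1
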